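**Strategy.** The target is a trimer of 8-methoxy-1-naphthol: naphthalene unit A (bonded through C2), central unit B (bonded through C4 and C2) and unit C (bonded through C4). Everything rests on cutting the bond between C2 of A and C4 of B. In one flask the key step lithiates the MOM ether of A at C2, the only C–H next to the C1 oxygen (peri carbon C8 carries OMe), turns the aryllithium into a borate and joins it by Suzuki-Miyaura coupling to a B–C dimer bearing chlorine at C4 of B, para to the B oxygen. That chlorine is carried through an earlier bromide-selective coupling that forms the B–C bond.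

Key step: step 6

Assumption: 8-methoxynaphthalen-1-ol (1) is taken as a purchasable compound; otherwise it is one step from naphthalene-1,8-diol (MeI, K2CO3, acetone).
Remark: the target has no stereocentre and its SMILES defines no configuration at the two biaryl axes, so no stereocontrol is planned.

**Step 1**
Reactants: 1 8-methoxynaphthalen-1-ol
Product: 2 4-chloro-8-methoxynaphthalen-1-ol
Conditions: SO2Cl2 (1.0 equiv), CH2Cl2, −20 to 0 °C
Reagents that add atoms: sulfuryl chloride, O=S(=O)(Cl)Cl
Why: Electrophilic aromatic chlorination of a 1-naphthol, in which the free C1 hydroxyl is the strongest donor and should steer SO2Cl2 to C4, the para alpha carbon of its own ring, ahead of the ortho carbon C2 and of the methoxy ring.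

**Step 2**
Reactants: 2 4-chloro-8-methoxynaphthalen-1-ol
Product: 3 4-chloro-8-methoxy-1-(methoxymethoxy)naphthalene
Conditions: NaH, THF/DMF, 0 °C; MOMCl, 0 °C to rt
Reagents that add atoms: chloromethyl methyl ether, COCCl
Why: Williamson-type O-alkylation of the sodium naphthoxide with MOMCl installs the acetal that directs the later lithiation and leaves with acid at the end.

**Step 3**
Reactants: 1 8-methoxynaphthalen-1-ol
Product: 4 4-bromo-8-methoxynaphthalen-1-ol
Conditions: NBS (1.0 equiv), MeCN, −20 to 0 °C, dark
Reagents that add atoms: N-bromosuccinimide, O=C1CCC(=O)N1Br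
Why: Electrophilic aromatic bromination with NBS in acetonitrile at low temperature, a para-selective method for 1-naphthols, should put bromine on C4 of the hydroxylated ring.

**Step 4**
Reactants: 3 4-chloro-8-methoxy-1-(methoxymethoxy)naphthalene; 4 4-bromo-8-methoxynaphthalen-1-ol
Product: 7 4-[4-chloro-8-methoxy-1-(methoxymethoxy)naphthalen-2-yl]-8-methoxynaphthalen-1-ol, via aryllithium 5 (not isolated), via lithium aryl triisopropyl borate 6 (not isolated)
Conditions: 3 (1.3 equiv), s-BuLi, TMEDA, THF, −78 °C; B(OiPr)3, −78 °C to rt; then 4, Pd(dppf)Cl2 (3 mol%), aq K3PO4, 60 °C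
Reagents that add atoms: none
Why: One-pot directed ortho-metalation, borylation and Suzuki-Miyaura coupling, in which the OMOM group (a stronger director than Cl or OMe) sends s-BuLi to C2, the borate couples with the C4–Br bond of 4, and Pd(dppf)Cl2 should leave the electron-rich aryl C–Cl bond untouched for step 6.

**Step 5**
Reactants: 1 8-methoxynaphthalen-1-ol
Product: 8 1-methoxy-8-(methoxymethoxy)naphthalene
Conditions: NaH, THF/DMF, 0 °C; MOMCl, 0 °C to rt
Reagents that add atoms: chloromethyl methyl ether, COCCl
Why: Williamson-type O-alkylation of the sodium naphthoxide gives the MOM ether whose acetal oxygen directs lithiation to C2.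

**Step 6**
Reactants: 8 1-methoxy-8-(methoxymethoxy)naphthalene; 7 4-[4-chloro-8-methoxy-1-(methoxymethoxy)naphthalen-2-yl]-8-methoxynaphthalen-1-ol
Product: 11 4-{8-methoxy-4-[8-methoxy-1-(methoxymethoxy)naphthalen-2-yl]-1-(methoxymethoxy)naphthalen-2-yl}-8-methoxynaphthalen-1-ol, via aryllithium 9 (not isolated), via lithium aryl triisopropyl borate 10 (not isolated)
Conditions: 8 (2.5 equiv), n-BuLi, TMEDA, THF, 0 °C; B(OiPr)3, −78 °C to rt; then 7, Pd(OAc)2 (5 mol%), XPhos (10 mol%), aq K3PO4, 65 °C
Reagents that add atoms: none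
Why: The OMOM group of 8 coordinates n-BuLi and delivers it to C2 of unit A (directed ortho-metalation; OMOM outranks OMe as a director and the peri carbon C8 is blocked), and aryllithium 9 is trapped as the lithium triisopropyl borate 10. Zerovalent palladium carrying XPhos inserts into the C4–Cl bond of unit B in 7, the borate transmetalates under aqueous K3PO4 and reductive elimination forms the C2(A)–C4(B) bond. The closest known reaction type is the one-pot lithiation/borylation/Suzuki-Miyaura coupling of lithium triisopropyl arylborates with hindered, electron-rich aryl chlorides under dialkylbiarylphosphine ligands. No ring is closed and no stereocentre is formed; the new biaryl axis is not configurationally defined in the target. The step needs site selectivity on both partners: on unit A it comes from the directing group, on unit B from the single carbon–halogen bond left in 7, placed para to the B oxygen in step 1 and spared in step 4. The free naphthol of unit C should be tolerated as its phenoxide, and the excess of 10 is meant to offset protodeboronation.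

**Step 7**
Reactants: 11 4-{8-methoxy-4-[8-methoxy-1-(methoxymethoxy)naphthalen-2-yl]-1-(methoxymethoxy)naphthalen-2-yl}-8-methoxynaphthalen-1-ol
Product: 12 4-[1-hydroxy-4-(1-hydroxy-8-methoxynaphthalen-2-yl)-8-methoxynaphthalen-2-yl]-8-methoxynaphthalen-1-ol
Conditions: 3 M aq HCl, MeOH/THF, 50 °C, argon, degassed solvents
Reagents that add atoms: none
Why: Acid-catalysed acetal exchange with methanol should cleave both MOM ethers while the aryl methyl ethers stay, and air is kept out because the electron-rich naphthols oxidise easily.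

**Compound list**
1 | 8-methoxynaphthalen-1-ol | COc1cccc2cccc(O)c12 | starting material
2 | 4-chloro-8-methoxynaphthalen-1-ol | COc1cccc2c(Cl)ccc(O)c12 | intermediate
3 | 4-chloro-8-methoxy-1-(methoxymethoxy)naphthalene | COCOc1ccc(Cl)c2cccc(OC)c12 | intermediate
4 | 4-bromo-8-methoxynaphthalen-1-ol | COc1cccc2c(Br)ccc(O)c12 | intermediate
5 | [4-chloro-8-methoxy-1-(methoxymethoxy)naphthalen-2-yl]lithium (not isolated) | [Li]c1cc(Cl)c2cccc(OC)c2c1OCOC | intermediate
6 | lithium [4-chloro-8-methoxy-1-(methoxymethoxy)naphthalen-2-yl]tri(propan-2-yloxy)borate (not isolated) | [Li+].COCOc1c([B-](OC(C)C)(OC(C)C)OC(C)C)cc(Cl)c2cccc(OC)c12 | intermediate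
7 | 4-[4-chloro-8-methoxy-1-(methoxymethoxy)naphthalen-2-yl]-8-methoxynaphthalen-1-ol (B–C dimer chloride) | COCOc1c(-c2ccc(O)c3c(OC)cccc23)cc(Cl)c2cccc(OC)c12 | intermediate
8 | 1-methoxy-8-(methoxymethoxy)naphthalene | COCOc1cccc2cccc(OC)c12 | intermediate
9 | [8-methoxy-1-(methoxymethoxy)naphthalen-2-yl]lithium (not isolated) | [Li]c1ccc2cccc(OC)c2c1OCOC | intermediate
10 | lithium [8-methoxy-1-(methoxymethoxy)naphthalen-2-yl]tri(propan-2-yloxy)borate (not isolated) | [Li+].COCOc1c([B-](OC(C)C)(OC(C)C)OC(C)C)ccc2cccc(OC)c12 | intermediate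
11 | 4-{8-methoxy-4-[8-methoxy-1-(methoxymethoxy)naphthalen-2-yl]-1-(methoxymethoxy)naphthalen-2-yl}-8-methoxynaphthalen-1-ol (bis-MOM trimer) | COCOc1c(-c2cc(-c3ccc(O)c4c(OC)cccc34)c(OCOC)c3c(OC)cccc23)ccc2cccc(OC)c12 | intermediate
12 | 4-[1-hydroxy-4-(1-hydroxy-8-methoxynaphthalen-2-yl)-8-methoxynaphthalen-2-yl]-8-methoxynaphthalen-1-ol | COc1cccc2ccc(-c3cc(-c4ccc(O)c5c(OC)cccc45)c(O)c4c(OC)cccc34)c(O)c12 | target

**Total steps:** 7. **Longest linear sequence:** 5 steps (steps 1, 2, 4, 6, 7; 1 to 2 to 3 to 7 to 11 to 12).

**Steps most likely to fail**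

Step 6 (key step). Oxidative addition into the hindered, electron-rich C4–Cl bond of unit B may be slow, so that protodeboronation of the ortho-alkoxy borate 10 back to 8 outruns the cross-coupling. The fallback exchanges the roles of the partners; it sets out from 7 and 9 and comes back at 11. Chloride 7 would be converted by Miyaura borylation (B2pin2, Pd(OAc)2, XPhos, KOAc, dioxane, 100 °C) into 4-[8-methoxy-1-(methoxymethoxy)-4-(4,4,5,5-tetramethyl-1,3,2-dioxaborolan-2-yl)naphthalen-2-yl]-8-methoxynaphthalen-1-ol F1. Aryllithium 9 would be quenched with I2 (THF, −78 °C) to give 2-iodo-8-methoxy-1-(methoxymethoxy)naphthalene F2. Suzuki-Miyaura coupling of F1 with F2 (Pd(PPh3)4, aq K3PO4, dioxane, 80 °C) should give 11. Palladium then inserts into an aryl iodide, and boron sits on a carbon without an ortho oxygen.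

Step 4. Lithiation of 3 may occur at C3 next to chlorine (followed by loss of LiCl to an aryne) or at C7 next to OMe instead of C2. The fallback fixes the metalation site with a halogen; it sets out from 2 and comes back at 5. Bromination of 2 (NBS, CH2Cl2, 0 °C), where only C2 is left open on the hydroxylated ring, would give 2-bromo-4-chloro-8-methoxynaphthalen-1-ol F3. Protection (NaH, MOMCl, THF/DMF) would give 2-bromo-4-chloro-8-methoxy-1-(methoxymethoxy)naphthalene F4. Bromine–lithium exchange (n-BuLi, THF, −78 °C), far faster than chlorine–lithium exchange, should give 5 without a regiochemical choice, and the route continues with B(OiPr)3 and 4 as in step 4.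

Step 1. The chlorinating agent may attack C2 or the methoxy ring (C5), or chlorinate twice, leaving a mixture of handles that is hard to separate. The fallback avoids every mono-para-halogenation (steps 2 to 4 become unnecessary); it sets out from 1 and comes back at 11.
- Exhaustive bromination of the hydroxylated ring (NBS, 2.05 equiv, MeCN, 0 °C) would give 2,4-dibromo-8-methoxynaphthalen-1-ol F5, which needs no ortho/para discrimination.
- Protection (NaH, MOMCl) would give 2,4-dibromo-8-methoxy-1-(methoxymethoxy)naphthalene F6.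
- n-BuLi (1.0 equiv, THF, −78 °C) should exchange only the bromine ortho to OMOM and give [4-bromo-8-methoxy-1-(methoxymethoxy)naphthalen-2-yl]lithium F7.
- Commercial juglone (O=C1C=CC(=O)c2c(O)cccc12) would be methylated (MeI, Ag2O, CH2Cl2, rt) to 5-methoxynaphthalene-1,4-dione F8.
- F7 would be added at −78 °C to an excess of F8. It should attack the C1 carbonyl, which is remote from the peri methoxy group and the more electrophilic one, giving racemic 4-[4-bromo-8-methoxy-1-(methoxymethoxy)naphthalen-2-yl]-4-hydroxy-8-methoxynaphthalen-1(4H)-one F9.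
- Reductive aromatisation of this quinol (Zn, AcOH, rt) would give 4-[4-bromo-8-methoxy-1-(methoxymethoxy)naphthalen-2-yl]-8-methoxynaphthalen-1-ol F10, the bromo analogue of 7.
- F10 would be coupled with borate 10 under the step 6 conditions to give 11.

**Further compounds**
F1 | step 6 | 4-[8-methoxy-1-(methoxymethoxy)-4-(4,4,5,5-tetramethyl-1,3,2-dioxaborolan-2-yl)naphthalen-2-yl]-8-methoxynaphthalen-1-ol | COCOc1c(-c2ccc(O)c3c(OC)cccc23)cc(B4OC(C)(C)C(C)(C)O4)c2cccc(OC)c12
F2 | step 6 | 2-iodo-8-methoxy-1-(methoxymethoxy)naphthalene | COCOc1c(I)ccc2cccc(OC)c12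
F3 | step 4 | 2-bromo-4-chloro-8-methoxynaphthalen-1-ol | COc1cccc2c(Cl)cc(Br)c(O)c12
F4 | step 4 | 2-bromo-4-chloro-8-methoxy-1-(methoxymethoxy)naphthalene | COCOc1c(Br)cc(Cl)c2cccc(OC)c12
F5 | step 1 | 2,4-dibromo-8-methoxynaphthalen-1-ol | COc1cccc2c(Br)cc(Br)c(O)c12
F6 | step 1 | 2,4-dibromo-8-methoxy-1-(methoxymethoxy)naphthalene | COCOc1c(Br)cc(Br)c2cccc(OC)c12
F7 | step 1 | [4-bromo-8-methoxy-1-(methoxymethoxy)naphthalen-2-yl]lithium | [Li]c1cc(Br)c2cccc(OC)c2c1OCOC
F8 | step 1 | 5-methoxynaphthalene-1,4-dione | COc1cccc2C(=O)C=CC(=O)c12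
F9 | step 1 | racemic 4-[4-bromo-8-methoxy-1-(methoxymethoxy)naphthalen-2-yl]-4-hydroxy-8-methoxynaphthalen-1(4H)-one | COCOc1c(C2(O)C=CC(=O)c3c(OC)cccc23)cc(Br)c2cccc(OC)c12
F10 | step 1 | 4-[4-bromo-8-methoxy-1-(methoxymethoxy)naphthalen-2-yl]-8-methoxynaphthalen-1-ol | COCOc1c(-c2ccc(O)c3c(OC)cccc23)cc(Br)c2cccc(OC)c12
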